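## Analysis of the target

Broussoflavonol D (32) is a 3,5,7-trihydroxyflavone (rings A and C) whose ring B is fused through C3' and the 4'-oxygen to a 2,2-dimethyl-2H-pyran (ring D). Ring B is therefore a benzene with five substituents and a single hydrogen at C6'. C8 of ring A carries a 1,1-dimethylallyl group with a quaternary benzylic carbon, and C2' carries a normal prenyl chain ortho to the C2–C1' bond. The molecule has no stereocentre, and the C2–C1' axis, with one ortho substituent on the ring B side, is not expected to be configurationally stable, so no stereochemical relationship has to be set. The sensitive groups are three electron-rich alkenes (the chromene, the trisubstituted prenyl alkene, and the terminal vinyl group beside the free 7-hydroxyl, which can close to a dihydrofuran under acid) and the 3-hydroxy-4-pyranone, which is air-sensitive in base. Four free hydroxyls beside these alkenes rule out hydrogenolysis and strong Lewis acids at the end. The difficulty is regiochemical: ring B needs carbon substituents on C1', C2' and C3' next to vicinal oxygens, and ring A must take the reverse prenyl group at C8 and not at C6. The strategy rests on one feature: C1' (bonded to C2 of ring C) and C2' (bearing the prenyl group) are adjacent and lie opposite the vicinal oxygens on C4' and C5', with C3' and C6' between them, which is the pattern a 2,3-dioxygenated buta-1,3-diene leaves when it adds across a disubstituted alkyne.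

## Retrosynthetic reasoning

**32 from 30 (through 31).** Only C–O bonds to protecting groups are cut. The 3-, 5- and 5'-oxygens are carried as methoxymethyl acetals and the 7-oxygen as an ester. The acetals are removed first, while the 7-oxygen is still acylated, so that no free 7-hydroxyl stands beside the vinyl group under acid. The ester of 31 is then removed by brief base methanolysis with exclusion of air, which is the only time the free 3-hydroxy-4-pyranone meets base.

**30 from 28 (through 29).** The bond between C8 and the quaternary carbon is cut and the group is returned to the 7-oxygen as a prenyl ether. The forward aromatic Claisen shift builds the quaternary centre with allyl inversion from an ether that is trivial to make. It must choose C8 over C6, and the freed 7-hydroxyl of 29 must be acylated as it forms so that it cannot react with the new vinyl group.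

**28 from 27.** The O1–C8a bond is cut. A fluorine at C8a, ortho to the C4 carbonyl, lets the enol oxygen of a 1,3-diketone close ring C by intramolecular nucleophilic aromatic substitution. This is chosen over a cyclodehydration because it needs no free ortho-hydroxyl on ring A and no acid.

**27 from 26, and 26 from 18 and 24.** The C3–C4 bond is cut. Ketone 18 already holds C2, C3 and the 3-oxygen, so ring A only has to deliver the C4 carbon. It comes as aldehyde 24 (aldol addition, then oxidation) and not as an acid chloride, because an acid chloride with an ortho methoxymethoxy group can be captured by that acetal oxygen. The aldol also removes any O- versus C-acylation question.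

**24 from 23, 22, 21 and 19.** Ring A is built from the fluoro-dimethoxybenzene 19 by formylation and ether cleavage. The two hydroxyls of 22 are told apart by the formyl group: the 4-hydroxyl is para to it and not hydrogen-bonded, so it takes the prenyl group (from 6); the chelated 6-hydroxyl is then protected.

**18 from 15, 14 and 13.** Ring D is opened at the C3'–C bond and traced to an aryl 1,1-dimethylpropargyl ether on the 4'-oxygen. The forward pericyclic cascade can only go to C3', the single free ortho carbon. In catechol 13 the 4'-hydroxyl is para to the ketone and the more acidic, which selects it for the ether.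

**13 from 11 (through 12).** The benzene ring is taken back to a cyclohexa-1,4-diene. The forward step is a dehydrogenation that the two enol ether oxygens make easy, followed by loss of the silyl groups.

**11 from 2 and 10.** This is the central disconnection: the C1'–C6' and C2'–C3' bonds of ring B are cut in a retro-[4+2] sense. It gives a symmetric diene 2, so there is no regiochemical issue, and an ynone 10 that already carries the prenyl chain and the two carbons and the oxygen of the C2–C3 unit. No cross-coupling or directed substitution on a crowded arene is needed.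

**10 from 7 and 5; 7 from 6; 5 from 4 and 3; 2 from 1.** The ynone is cut at the acyl–alkyne bond into the acetylide 8 of enyne 7 and the N-methoxy-N-methylamide 5. The amide holds the adduct 9 until work-up, so the base-sensitive skipped enynone never meets base. Enyne 7 comes from 6 and an ethynyl nucleophile, 5 from glycolate 3 via 4, and 2 by double enol silylation of 1.

## Alternatives that were turned down

**Alternative 1:** The two methyl–carbon bonds of the quaternary carbon on C8 are disconnected, the vinyl group being a former lactone carbonyl.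
- Forward key step: 4,6-dimethoxybenzofuran-2(3H)-one A1 is deprotonated twice at C3 by a hydride base and methylated twice to 4,6-dimethoxy-3,3-dimethylbenzofuran-2(3H)-one A2. Reduction to the lactol and methylenation would open it to 3,5-dimethoxy-2-(2-methylbut-3-en-2-yl)phenol A3, whose hydroxyl becomes O1.
- For it: the reverse prenyl group is placed by construction, with no choice between C6 and C8. On this point it is stronger than the Claisen shift of step 18.
- Against it: A3 brings ring A as a phenol with two methyl ethers. Ring C would have to be closed by C-acylation ortho to the phenol, where two free positions compete. The 7-O-methyl group can only be removed with strong Lewis acids that the chromene, the prenyl chain and the vinyl group would not survive. Ring B, the harder half, is not addressed.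
- Comparison: the chosen route accepts a site-selectivity risk on ring A, but it builds ring B in one cycloaddition and ends with acetal and ester cleavage only.

**Alternative 2:** The C2–C1' bond is disconnected after tying ring B to the 3-oxygen through an ester whose carbonyl is the future C2' carbon.
- Forward key step: in the chromon-3-yl 2-bromoaroate A4, zerovalent palladium inserts into the C1'–Br bond and arylates the C2–H position by concerted metalation–deprotonation. This closes a six-membered lactone and gives the lactone-bridged flavonol A5.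
- For it: it is highly convergent and intramolecular, so there is no site ambiguity at C2, and the hindered C2–C1' bond is made late with rings A, C and D complete. In convergence and in forming that bond it is as strong as or stronger than steps 15 to 17.
- Against it: C2' arrives as one carbonyl carbon. After lactone opening it must be turned into a five-carbon prenyl chain (reduction, activation of a benzylic alcohol beside a free 3-hydroxyl, sp3–sp2 coupling), late and in the presence of a terminal vinyl group that the palladium step must also tolerate. The bromo acid half of A4 is itself a pentasubstituted benzene whose synthesis is left open.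
- Comparison: in the chosen route the prenyl chain is in place from the alkyne and ring B is built, not decorated. What is given up is the late convergent union.

**Alternative 3:** The C2'–CH2 and C3'–acyl bonds are disconnected; both carbon arms are inserted into a preformed dioxygenated benzene.
- Forward key step: the enolate of methyl 5-methyl-3-oxohex-4-enoate A6 adds to 3,4-dimethoxybenzyne A7, released by fluoride from 2,3-dimethoxy-6-(trimethylsilyl)phenyl trifluoromethanesulfonate A8. The aryl anion closes onto the ketone and the cyclobutoxide fragments to methyl 2-[3,4-dimethoxy-2-(3-methylbut-2-enoyl)phenyl]acetate A9, with no ring closed.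
- For it: one mild operation sets two adjacent C–C bonds, with regiochemistry dictated by the alkoxy group next to the aryne, and the enoyl arm holds every carbon of ring D. For the pyran carbons it is the stronger answer.
- Against it: in A9 the future C1' is still a C–H bond and would have to be functionalised later against C6'. The acetate arm must become a prenyl group, and the enone must become a chromene through a chromanone (selective 4'-O-demethylation, oxa-Michael closure, reduction, dehydration). The other methyl ether must then be cleaved beside acid-sensitive alkenes.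
- Comparison: the cycloaddition of step 6 gives C1' already bonded to the future C2 and C3, the prenyl chain complete, and both oxygens as silyl ethers that fall off in methanol. It is shorter by several functional-group changes.

Key step: step 6

Remark on the chemistry: metal and boron alkoxides and phenoxides that are only protonated on work-up (the lithium aldolate of step 15, the aryl borates of step 12, the potassium phenoxides of step 19) are counted with their neutral forms; the minor regioisomers of steps 4 and 11 are assumed to be removed by distillation and crystallisation; 26 and 27 carry stereocentres that are formed without control and vanish in step 17.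

## Route

Step 1
Reactants: 1 2,3-butanedione
Product: 2 2,3-bis(trimethylsilyloxy)buta-1,3-diene
Conditions: Me3SiCl, Et3N, LiBr, THF, 0 to 40 °C
Reagents that add atoms: chlorotrimethylsilane, C[Si](C)(C)Cl
Why: Soft enolisation of both acetyl groups and O-silylation give the bis(silyl enol ether); the diene is distilled and stored free of amine salts.

Step 2
Reactants: 3 methyl glycolate
Product: 4 methyl 2-(methoxymethoxy)acetate
Conditions: MOMCl, i-Pr2NEt, CH2Cl2, 0 °C to rt
Reagents that add atoms: chloromethyl methyl ether, COCCl
Why: O-Alkylation of the primary alcohol by the oxocarbenium-type chloride under a hindered amine base; the acetal will serve as the 3-O protecting group to the end.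

Step 3
Reactants: 4 methyl 2-(methoxymethoxy)acetate
Product: 5 N-methoxy-2-(methoxymethoxy)-N-methylacetamide
Conditions: MeNH(OMe)·HCl, i-PrMgCl, THF, −20 to 0 °C
Reagents that add atoms: N,O-dimethylhydroxylamine hydrochloride, CNOC.Cl
Why: The magnesium amide formed in the flask aminolyses the activated α-alkoxy ester (ester-to-N-methoxy-N-methylamide exchange).

Step 4
Reactants: 6 prenyl bromide (1-bromo-3-methylbut-2-ene)
Product: 7 5-methylhex-4-en-1-yne
Conditions: HC≡CMgBr, CuCl (cat.), THF, 0 to 50 °C
Reagents that add atoms: ethynylmagnesium bromide, C#C[Mg]Br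
Why: Copper-catalysed coupling of an alkynyl Grignard reagent with an allylic bromide; attack at the primary terminus (SN2) should dominate over the hindered tertiary terminus (SN2'), and the volatile enyne is purified by distillation.

Step 5
Reactants: 7 5-methylhex-4-en-1-yne; 5 N-methoxy-2-(methoxymethoxy)-N-methylacetamide
Product: 10 1-(methoxymethoxy)-7-methyloct-6-en-3-yn-2-one, via lithium acetylide 8 (not isolated), via lithium hemiaminal alkoxide 9 (not isolated)
Conditions: n-BuLi, THF, −78 °C; then 5, −78 to 0 °C; cold aq NH4Cl
Reagents that add atoms: none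
Why: The terminal C–H is far more acidic than the doubly activated CH2, so one equivalent of base gives only acetylide 8, which acylates on the amide. The chelated adduct 9 prevents over-addition and releases the base-sensitive skipped enynone only at the neutral quench.

Step 6
Reactants: 2 2,3-bis(trimethylsilyloxy)buta-1,3-diene; 10 1-(methoxymethoxy)-7-methyloct-6-en-3-yn-2-one
Product: 11 2-(methoxymethoxy)-1-[2-(3-methylbut-2-en-1-yl)-4,5-bis(trimethylsilyloxy)cyclohexa-1,4-dien-1-yl]ethanone
Conditions: 2 (3 equiv), BHT (cat.), PhMe, 130 °C, sealed tube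
Reagents that add atoms: none
Why: Diene 2 (HOMO raised by two silyloxy groups) and the ketone-activated triple bond of 10 (low LUMO) combine in a concerted, suprafacial [4+2] cycloaddition of normal electron demand. The closest known reaction type is the Diels–Alder addition of 2-silyloxy- and 2,3-bis(silyloxy)buta-1,3-dienes to acetylenic ketones and esters, whose cyclohexa-1,4-diene adducts are dehydrogenated to phenols and catechols. The six-membered carbocycle that becomes ring B is closed by intermolecular cycloaddition: the two diene termini bond to the two alkyne carbons, forming C1'–C6' and C2'–C3' (ring B numbering) in one step. No stereocentre is formed. No regiochemical question arises because 2 is C2-symmetric; the selectivity needed is chemoselectivity for the conjugated alkyne over the isolated trisubstituted alkene, which the ketone secures. The reaction is run without Lewis acid, which would divert the silyl enol ether into Mukaiyama–Michael addition, and without base or protic acid, which would isomerise the skipped enynone or hydrolyse the diene; BHT suppresses radical polymerisation. An excess of 2 offsets its low s-cis population.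

Step 7
Reactants: 11 2-(methoxymethoxy)-1-[2-(3-methylbut-2-en-1-yl)-4,5-bis(trimethylsilyloxy)cyclohexa-1,4-dien-1-yl]ethanone
Product: 13 1-[4,5-dihydroxy-2-(3-methylbut-2-en-1-yl)phenyl]-2-(methoxymethoxy)ethanone, via bis(trimethylsilyl) aryl ether 12 (not isolated)
Conditions: DDQ (1 equiv), PhMe, 0 °C to rt, filter; then MeOH, citric acid (cat.), rt
Reagents that add atoms: none
Why: DDQ abstracts hydride from a doubly allylic CH2 flanked by the enol ether, and proton loss aromatises the ring (quinone dehydrogenation of a cyclohexa-1,4-diene). One equivalent at low temperature avoids oxidation to the ortho-quinone, and the aryl silyl ethers of 12 are methanolysed under acid too weak to touch the alkyl acetal.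

Step 8
Reactants: 13 1-[4,5-dihydroxy-2-(3-methylbut-2-en-1-yl)phenyl]-2-(methoxymethoxy)ethanone
Product: 14 1-[5-hydroxy-4-(2-methylbut-3-yn-2-yloxy)-2-(3-methylbut-2-en-1-yl)phenyl]-2-(methoxymethoxy)ethanone
Conditions: HC≡CCMe2Cl, DBU (1 equiv), CuCl2 (cat.), MeCN, 0 °C
Reagents that add atoms: 3-chloro-3-methylbut-1-yne, CC(C)(Cl)C#C
Why: The 4'-hydroxyl is para to the ketone and clearly the more acidic, so one equivalent of amidine base forms mainly its phenoxide, which is captured by the copper allenylidene from the tertiary propargylic chloride (copper-catalysed O-propargylation of phenols).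

Step 9
Reactants: 14 1-[5-hydroxy-4-(2-methylbut-3-yn-2-yloxy)-2-(3-methylbut-2-en-1-yl)phenyl]-2-(methoxymethoxy)ethanone
Product: 15 2-(methoxymethoxy)-1-[5-(methoxymethoxy)-4-(2-methylbut-3-yn-2-yloxy)-2-(3-methylbut-2-en-1-yl)phenyl]ethanone
Conditions: MOMCl, i-Pr2NEt, CH2Cl2, 0 °C to rt
Reagents that add atoms: chloromethyl methyl ether, COCCl
Why: Acetal protection of the remaining phenol; it blocks C5' for the next step and keeps the phenol away from the later oxidant.

Step 10
Reactants: 15 2-(methoxymethoxy)-1-[5-(methoxymethoxy)-4-(2-methylbut-3-yn-2-yloxy)-2-(3-methylbut-2-en-1-yl)phenyl]ethanone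
Product: 18 2-(methoxymethoxy)-1-[8-(methoxymethoxy)-2,2-dimethyl-5-(3-methylbut-2-en-1-yl)-2H-chromen-6-yl]ethanone, via allenyl phenol 16 (not isolated), via ortho-quinone methide 17 (not isolated)
Conditions: PhNEt2, 190 °C
Reagents that add atoms: none
Why: Aryl propargyl ether Claisen shift to C3', the only free ortho carbon, and enolisation give 16; a 1,5-hydrogen shift gives 17, which closes by oxa-6π electrocyclisation to the 2,2-dimethylchromene. The gem-dimethyl group accelerates the first step.

Step 11
Reactants: 19 1-fluoro-3,5-dimethoxybenzene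
Product: 21 2-fluoro-4,6-dimethoxybenzaldehyde, via aryl iminium chloride 20 (not isolated)
Conditions: POCl3, DMF, 0 to 60 °C; then H2O
Reagents that add atoms: N,N-dimethylformamide, CN(C)C=O; water, O
Why: Vilsmeier–Haack formylation para to one methoxy group and ortho to the other, at the less crowded position beside fluorine and not between the two methoxy groups; hydrolysis of 20 gives the aldehyde.

Step 12
Reactants: 21 2-fluoro-4,6-dimethoxybenzaldehyde
Product: 22 2-fluoro-4,6-dihydroxybenzaldehyde
Conditions: BBr3, CH2Cl2, −78 °C to rt; then H2O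
Reagents that add atoms: none
Why: Lewis-acid cleavage of both aryl methyl ethers (the ortho one assisted by the carbonyl, the para one by excess reagent); the aryl fluoride is inert, and this is done before any alkene is present.

Step 13
Reactants: 22 2-fluoro-4,6-dihydroxybenzaldehyde; 6 prenyl bromide
Product: 23 2-fluoro-6-hydroxy-4-[(3-methylbut-2-en-1-yl)oxy]benzaldehyde
Conditions: K2CO3 (1 equiv), acetone, rt
Reagents that add atoms: none
Why: Williamson etherification at the 4-hydroxyl, which is para to the formyl group, more acidic and not hydrogen-bonded; the chelated 6-hydroxyl stays free under one equivalent of weak base.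

Step 14
Reactants: 23 2-fluoro-6-hydroxy-4-[(3-methylbut-2-en-1-yl)oxy]benzaldehyde
Product: 24 2-fluoro-6-(methoxymethoxy)-4-[(3-methylbut-2-en-1-yl)oxy]benzaldehyde
Conditions: MOMCl, i-Pr2NEt, CH2Cl2, 0 °C to rt
Reagents that add atoms: chloromethyl methyl ether, COCCl
Why: Acetal protection of the chelated phenol; a non-chelating 5-O substituent is also what the later Claisen shift needs for C8 selectivity.

Step 15
Reactants: 18 2-(methoxymethoxy)-1-[8-(methoxymethoxy)-2,2-dimethyl-5-(3-methylbut-2-en-1-yl)-2H-chromen-6-yl]ethanone; 24 2-fluoro-6-(methoxymethoxy)-4-[(3-methylbut-2-en-1-yl)oxy]benzaldehyde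
Product: 26 3-[2-fluoro-6-(methoxymethoxy)-4-(3-methylbut-2-en-1-yloxy)phenyl]-3-hydroxy-2-(methoxymethoxy)-1-[8-(methoxymethoxy)-2,2-dimethyl-5-(3-methylbut-2-en-1-yl)-2H-chromen-6-yl]propan-1-one (mixture of racemic diastereomers), via lithium enolate 25 (not isolated)
Conditions: LiN(SiMe3)2, THF, −78 °C; then 24, −78 °C; AcOH
Reagents that add atoms: none
Why: Crossed aldol addition: the α-alkoxy ketone is the only enolisable partner and gives the chelated (Z)-enolate 25, which adds to the non-enolisable aldehyde. The cold acidic quench prevents retro-aldol, and the two new stereocentres are of no consequence because both are destroyed later.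

Step 16
Reactants: 26 aldol adduct (mixture of racemic diastereomers)
Product: 27 1-[2-fluoro-6-(methoxymethoxy)-4-(3-methylbut-2-en-1-yloxy)phenyl]-2-(methoxymethoxy)-3-[8-(methoxymethoxy)-2,2-dimethyl-5-(3-methylbut-2-en-1-yl)-2H-chromen-6-yl]propane-1,3-dione (racemic, in equilibrium with its enols)
Conditions: Dess–Martin periodinane, NaHCO3, CH2Cl2, 0 °C to rt
Reagents that add atoms: none
Why: Hypervalent-iodine oxidation of a β-hydroxy ketone to the 1,3-diketone; the bicarbonate buffer protects the acetals, and a small excess at low temperature limits over-oxidation at C2.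

Step 17
Reactants: 27 1,3-diketone
Product: 28 3,5-bis(methoxymethoxy)-2-[8-(methoxymethoxy)-2,2-dimethyl-5-(3-methylbut-2-en-1-yl)-2H-chromen-6-yl]-7-[(3-methylbut-2-en-1-yl)oxy]-4H-chromen-4-one
Conditions: K2CO3, DMF, 70 °C
Reagents that add atoms: none
Why: The enolate oxygen on the ring B side attacks the C–F carbon ortho to the other carbonyl (intramolecular nucleophilic aromatic substitution through a Meisenheimer adduct), closing the six-membered pyranone. Both alkoxy groups of ring A are meta to the fluorine and do not deactivate that carbon by resonance.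

Step 18
Reactants: 28 7-O-prenyl flavone
Product: 30 3,5-bis(methoxymethoxy)-2-[8-(methoxymethoxy)-2,2-dimethyl-5-(3-methylbut-2-en-1-yl)-2H-chromen-6-yl]-8-(2-methylbut-3-en-2-yl)-4-oxo-4H-chromen-7-yl butanoate, via 7-hydroxy flavone 29 (not isolated)
Conditions: (n-PrCO)2O, PhNEt2, 190 °C
Reagents that add atoms: butanoic anhydride, CCCC(=O)OC(=O)CCC
Why: Aromatic Claisen rearrangement: a [3,3] shift with allyl inversion carries the prenyl group from O7 to the ortho carbon as the quaternary 1,1-dimethylallyl group. C8 should be preferred over C6 because the C7–C8 bond of a 4H-chromen-4-one has the higher π-bond order and the non-chelated 5-alkoxy group directs para to itself. Phenol 29 is acylated as it forms, which closes off the abnormal Claisen pathway and ring closure onto the vinyl group; any acetal exchanged for butanoyl at this temperature would be removed in step 19 as well.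

Step 19
Reactants: 30 7-butanoate
Product: 32 Broussoflavonol D, via 7-O-butanoyl triol 31 (not isolated)
Conditions: HCl, i-PrOH–THF, 40 °C; evaporate; then K2CO3, MeOH (degassed), 0 °C, Ar; AcOH
Reagents that add atoms: none
Why: Acid-catalysed acetal exchange with 2-propanol removes the three methoxymethyl groups while the 7-oxygen is still acylated, so no free 7-hydroxyl stands beside the vinyl group under acid; the secondary alcohol and the quaternary carbon ortho to the ester keep acid transesterification of the aryl butanoate slow. Carbonate methanolysis of the aryl ester of 31 under argon, ended by an acetic acid quench, then frees the 7-hydroxyl in a brief cold base stage that should spare the 3-hydroxy-4-pyranone.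

## Compound list

1 | 2,3-butanedione | CC(=O)C(C)=O | starting material
2 | 2,3-bis(trimethylsilyloxy)buta-1,3-diene | C=C(O[Si](C)(C)C)C(=C)O[Si](C)(C)C | intermediate
3 | methyl glycolate | COC(=O)CO | starting material
4 | methyl 2-(methoxymethoxy)acetate | COCOCC(=O)OC | intermediate
5 | N-methoxy-2-(methoxymethoxy)-N-methylacetamide | COCOCC(=O)N(C)OC | intermediate
6 | prenyl bromide (1-bromo-3-methylbut-2-ene) | CC(C)=CCBr | starting material
7 | 5-methylhex-4-en-1-yne | C#CCC=C(C)C | intermediate
8 | (5-methylhex-4-en-1-yn-1-yl)lithium | [Li]C#CCC=C(C)C | intermediate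
9 | lithium 2-[methoxy(methyl)amino]-1-(methoxymethoxy)-7-methyloct-6-en-3-yn-2-olate (racemic) | COCOCC(O[Li])(C#CCC=C(C)C)N(C)OC | intermediate
10 | 1-(methoxymethoxy)-7-methyloct-6-en-3-yn-2-one | COCOCC(=O)C#CCC=C(C)C | intermediate
11 | 2-(methoxymethoxy)-1-[2-(3-methylbut-2-en-1-yl)-4,5-bis(trimethylsilyloxy)cyclohexa-1,4-dien-1-yl]ethanone | COCOCC(=O)C1=C(CC=C(C)C)CC(O[Si](C)(C)C)=C(O[Si](C)(C)C)C1 | intermediate
12 | 2-(methoxymethoxy)-1-[2-(3-methylbut-2-en-1-yl)-4,5-bis(trimethylsilyloxy)phenyl]ethanone | COCOCC(=O)c1cc(O[Si](C)(C)C)c(O[Si](C)(C)C)cc1CC=C(C)C | intermediate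
13 | 1-[4,5-dihydroxy-2-(3-methylbut-2-en-1-yl)phenyl]-2-(methoxymethoxy)ethanone | COCOCC(=O)c1cc(O)c(O)cc1CC=C(C)C | intermediate
14 | 1-[5-hydroxy-4-(2-methylbut-3-yn-2-yloxy)-2-(3-methylbut-2-en-1-yl)phenyl]-2-(methoxymethoxy)ethanone | COCOCC(=O)c1cc(O)c(OC(C)(C)C#C)cc1CC=C(C)C | intermediate
15 | 2-(methoxymethoxy)-1-[5-(methoxymethoxy)-4-(2-methylbut-3-yn-2-yloxy)-2-(3-methylbut-2-en-1-yl)phenyl]ethanone | COCOCC(=O)c1cc(OCOC)c(OC(C)(C)C#C)cc1CC=C(C)C | intermediate
16 | 1-[4-hydroxy-5-(methoxymethoxy)-3-(3-methylbuta-1,2-dien-1-yl)-2-(3-methylbut-2-en-1-yl)phenyl]-2-(methoxymethoxy)ethanone | COCOCC(=O)c1cc(OCOC)c(O)c(C=C=C(C)C)c1CC=C(C)C | intermediate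
17 | 6-(methoxymethoxy)-4-[2-(methoxymethoxy)acetyl]-3-(3-methylbut-2-en-1-yl)-2-(3-methylbut-2-en-1-ylidene)cyclohexa-3,5-dien-1-one (alkene geometry not defined) | COCOCC(=O)C1=C(CC=C(C)C)C(=CC=C(C)C)C(=O)C(OCOC)=C1 | intermediate
18 | 2-(methoxymethoxy)-1-[8-(methoxymethoxy)-2,2-dimethyl-5-(3-methylbut-2-en-1-yl)-2H-chromen-6-yl]ethanone | COCOCC(=O)c1cc(OCOC)c2OC(C)(C)C=Cc2c1CC=C(C)C | intermediate
19 | 1-fluoro-3,5-dimethoxybenzene | COc1cc(F)cc(OC)c1 | starting material
20 | N-[(2-fluoro-4,6-dimethoxyphenyl)methylidene]-N-methylmethanaminium chloride | COc1cc(F)c(C=[N+](C)C)c(OC)c1.[Cl-] | intermediate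
21 | 2-fluoro-4,6-dimethoxybenzaldehyde | COc1cc(F)c(C=O)c(OC)c1 | intermediate
22 | 2-fluoro-4,6-dihydroxybenzaldehyde | O=Cc1c(O)cc(O)cc1F | intermediate
23 | 2-fluoro-6-hydroxy-4-[(3-methylbut-2-en-1-yl)oxy]benzaldehyde | O=Cc1c(O)cc(OCC=C(C)C)cc1F | intermediate
24 | 2-fluoro-6-(methoxymethoxy)-4-[(3-methylbut-2-en-1-yl)oxy]benzaldehyde | O=Cc1c(OCOC)cc(OCC=C(C)C)cc1F | intermediate
25 | lithium (Z)-2-(methoxymethoxy)-1-[8-(methoxymethoxy)-2,2-dimethyl-5-(3-methylbut-2-en-1-yl)-2H-chromen-6-yl]ethen-1-olate | [Li]O/C(=C\OCOC)c1cc(OCOC)c2OC(C)(C)C=Cc2c1CC=C(C)C | intermediate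
26 | 3-[2-fluoro-6-(methoxymethoxy)-4-(3-methylbut-2-en-1-yloxy)phenyl]-3-hydroxy-2-(methoxymethoxy)-1-[8-(methoxymethoxy)-2,2-dimethyl-5-(3-methylbut-2-en-1-yl)-2H-chromen-6-yl]propan-1-one (mixture of racemic diastereomers) | COCOC(C(O)c1c(F)cc(OCC=C(C)C)cc1OCOC)C(=O)c1cc(OCOC)c2OC(C)(C)C=Cc2c1CC=C(C)C | intermediate
27 | 1-[2-fluoro-6-(methoxymethoxy)-4-(3-methylbut-2-en-1-yloxy)phenyl]-2-(methoxymethoxy)-3-[8-(methoxymethoxy)-2,2-dimethyl-5-(3-methylbut-2-en-1-yl)-2H-chromen-6-yl]propane-1,3-dione (racemic) | COCOC(C(=O)c1c(F)cc(OCC=C(C)C)cc1OCOC)C(=O)c1cc(OCOC)c2OC(C)(C)C=Cc2c1CC=C(C)C | intermediate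
28 | 3,5-bis(methoxymethoxy)-2-[8-(methoxymethoxy)-2,2-dimethyl-5-(3-methylbut-2-en-1-yl)-2H-chromen-6-yl]-7-[(3-methylbut-2-en-1-yl)oxy]-4H-chromen-4-one | COCOc1c(-c2cc(OCOC)c3OC(C)(C)C=Cc3c2CC=C(C)C)oc2cc(OCC=C(C)C)cc(OCOC)c2c1=O | intermediate
29 | 7-hydroxy-3,5-bis(methoxymethoxy)-2-[8-(methoxymethoxy)-2,2-dimethyl-5-(3-methylbut-2-en-1-yl)-2H-chromen-6-yl]-8-(2-methylbut-3-en-2-yl)-4H-chromen-4-one | COCOc1c(-c2cc(OCOC)c3OC(C)(C)C=Cc3c2CC=C(C)C)oc2c(C(C)(C)C=C)c(O)cc(OCOC)c2c1=O | intermediate
30 | 3,5-bis(methoxymethoxy)-2-[8-(methoxymethoxy)-2,2-dimethyl-5-(3-methylbut-2-en-1-yl)-2H-chromen-6-yl]-8-(2-methylbut-3-en-2-yl)-4-oxo-4H-chromen-7-yl butanoate | COCOc1c(-c2cc(OCOC)c3OC(C)(C)C=Cc3c2CC=C(C)C)oc2c(C(C)(C)C=C)c(OC(=O)CCC)cc(OCOC)c2c1=O | intermediate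
31 | 3,5-dihydroxy-2-[8-hydroxy-2,2-dimethyl-5-(3-methylbut-2-en-1-yl)-2H-chromen-6-yl]-8-(2-methylbut-3-en-2-yl)-4-oxo-4H-chromen-7-yl butanoate | Oc1c(-c2cc(O)c3OC(C)(C)C=Cc3c2CC=C(C)C)oc2c(C(C)(C)C=C)c(OC(=O)CCC)cc(O)c2c1=O | intermediate
32 | Broussoflavonol D, 3,5,7-trihydroxy-2-[8-hydroxy-2,2-dimethyl-5-(3-methylbut-2-en-1-yl)-2H-chromen-6-yl]-8-(2-methylbut-3-en-2-yl)-4H-chromen-4-one | C=CC(C)(C)c1c(O)cc(O)c2c(=O)c(O)c(-c3cc(O)c4c(c3CC=C(C)C)C=CC(C)(C)O4)oc12 | target

## Step count and least certain steps

Total: 19 steps. Longest linear sequence: 13 steps, from methyl glycolate 3 (steps 2, 3, 5, 6, 7, 8, 9, 10, 15, 16, 17, 18, 19). The ynone 10 is reached in four steps and the diene 2 in one.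

**Step 6 (key step).** The most likely failure is a slow cycloaddition. The internal ynone is a modest dienophile and the diene populates its s-cis form poorly, so thermal isomerisation of the skipped enynone to a conjugated allene, or desilylation and oligomerisation of the diene, may outrun ring formation. Fallback: an s-cis-locked diene. It sets out from ynone 10. Radical bromination of commercial 4,5-dimethyl-1,3-dioxol-2-one with NBS gives 4,5-bis(bromomethyl)-1,3-dioxol-2-one F1. Zn removes both bromines to give 4,5-dimethylene-1,3-dioxolan-2-one F2, which is trapped by 10 at moderate temperature as the dihydrobenzodioxolone adduct F3. DDQ dehydrogenates F3 to the catechol carbonate F4, and methanolysis with a trace of K2CO3 at 0 °C comes back to the route at catechol 13.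

**Step 18.** The risk is poor site selectivity of the sigmatropic shift between C8 and C6. A second risk is incomplete trapping, which would let the abnormal Claisen pathway and ring closure onto the vinyl group compete at 190 °C. Fallback: move the shift to ring A before the coupling. There the site is set by a different element (the 6-alkoxy group, para to C3) and the isomers can be separated on a small molecule. It sets out from aldehyde 24, which under the conditions of step 18 should rearrange to 2-fluoro-4-hydroxy-6-(methoxymethoxy)-3-(2-methylbut-3-en-2-yl)benzaldehyde F5, acylated as it forms to 3-fluoro-4-formyl-5-(methoxymethoxy)-2-(2-methylbut-3-en-2-yl)phenyl butanoate F6. Addition of enolate 25 at −78 °C gives the aldol adduct F7, Dess–Martin oxidation gives the 1,3-diketone F8, and K2CO3 in dry DMF closes ring C with loss of fluoride, rejoining the route at butanoate 30.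

**Step 8.** The risk is loss of discrimination between the two phenols (alkylation at the 5'-oxygen or at both). Chelation of copper by the catechol could also stall the catalyst. Fallback: discriminate by silyl ether lability. It sets out from catechol 13. TBSCl and imidazole give the bis(tert-butyldimethylsilyl) ether F9. The silyl ether para to the ketone, which leaves as the better phenoxide, is cleaved with K2CO3 in MeOH at 0 °C to the 4'-phenol F10. Propargylation as in step 8, now with one free hydroxyl, gives the silyl-protected propargyl ether F11, and Bu4NF comes back to the route at 14.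

**Step 15.** The risk is reversal of the aldol addition. The aldehyde is electron-rich and carries two ortho substituents, so the aldolate may revert or eliminate on warming, and the diastereomer mixture complicates handling. Fallback: acylation in place of aldol and oxidation, with an acyl donor that forms without acid. It sets out from aldehyde 24. Chlorite oxidation (NaClO2, NaH2PO4, 2-methylbut-2-ene) gives 2-fluoro-6-(methoxymethoxy)-4-[(3-methylbut-2-en-1-yl)oxy]benzoic acid F12. 1-(Methylsulfonyl)benzotriazole and Et3N convert it into the N-acylbenzotriazole F13. C-acylation of enolate 25 with F13 comes back to the route at diketone 27.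

**Step 19.** The risk in the acid stage is premature acid-catalysed loss of the 7-O-butanoyl group while the slowest acetal (5'-O) is being cleaved, which would let the 7-hydroxyl close onto the vinyl group, or acid addition to the prenyl alkene. The risk in the base stage is oxidative degradation of the free 3-hydroxy-4-pyranone if air is not excluded. Fallback: remove the acetals before the reverse prenyl group exists and finish under base only. It sets out from flavone 28. Dilute HCl in MeOH gives 3,5-dihydroxy-2-[8-hydroxy-2,2-dimethyl-5-(3-methylbut-2-en-1-yl)-2H-chromen-6-yl]-7-[(3-methylbut-2-en-1-yl)oxy]-4H-chromen-4-one F14. Butanoic anhydride, pyridine and DMAP give the tributanoate F15. The Claisen shift under the conditions of step 18 gives the 7-hydroxy tributanoate F16, which is butanoylated as it forms to the tetrabutanoate F17. K2CO3 in degassed MeOH with an acetic acid quench comes back to the route at 32.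

## Further compounds

F1 | step 6 | 4,5-bis(bromomethyl)-1,3-dioxol-2-one | O=C1OC(CBr)=C(CBr)O1
F2 | step 6 | 4,5-dimethylene-1,3-dioxolan-2-one | C=C1OC(=O)OC1=C
F3 | step 6 | 5-[2-(methoxymethoxy)acetyl]-6-(3-methylbut-2-en-1-yl)-4,7-dihydro-1,3-benzodioxol-2-one | COCOCC(=O)C1=C(CC=C(C)C)CC2=C(C1)OC(=O)O2
F4 | step 6 | 5-[2-(methoxymethoxy)acetyl]-6-(3-methylbut-2-en-1-yl)-1,3-benzodioxol-2-one | COCOCC(=O)c1cc2OC(=O)Oc2cc1CC=C(C)C
F5 | step 18 | 2-fluoro-4-hydroxy-6-(methoxymethoxy)-3-(2-methylbut-3-en-2-yl)benzaldehyde | O=Cc1c(OCOC)cc(O)c(C(C)(C)C=C)c1F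
F6 | step 18 | 3-fluoro-4-formyl-5-(methoxymethoxy)-2-(2-methylbut-3-en-2-yl)phenyl butanoate | CCCC(=O)Oc1cc(OCOC)c(C=O)c(F)c1C(C)(C)C=C
F7 | step 18 | 3-fluoro-4-{1-hydroxy-2-(methoxymethoxy)-3-[8-(methoxymethoxy)-2,2-dimethyl-5-(3-methylbut-2-en-1-yl)-2H-chromen-6-yl]-3-oxopropyl}-5-(methoxymethoxy)-2-(2-methylbut-3-en-2-yl)phenyl butanoate (mixture of racemic diastereomers) | COCOC(C(O)c1c(F)c(C(C)(C)C=C)c(OC(=O)CCC)cc1OCOC)C(=O)c1cc(OCOC)c2OC(C)(C)C=Cc2c1CC=C(C)C
F8 | step 18 | 3-fluoro-5-(methoxymethoxy)-4-{2-(methoxymethoxy)-3-[8-(methoxymethoxy)-2,2-dimethyl-5-(3-methylbut-2-en-1-yl)-2H-chromen-6-yl]-3-oxopropanoyl}-2-(2-methylbut-3-en-2-yl)phenyl butanoate (racemic) | COCOC(C(=O)c1c(F)c(C(C)(C)C=C)c(OC(=O)CCC)cc1OCOC)C(=O)c1cc(OCOC)c2OC(C)(C)C=Cc2c1CC=C(C)C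
F9 | step 8 | 1-[4,5-bis(tert-butyldimethylsilyloxy)-2-(3-methylbut-2-en-1-yl)phenyl]-2-(methoxymethoxy)ethanone | COCOCC(=O)c1cc(O[Si](C)(C)C(C)(C)C)c(O[Si](C)(C)C(C)(C)C)cc1CC=C(C)C
F10 | step 8 | 1-[5-(tert-butyldimethylsilyloxy)-4-hydroxy-2-(3-methylbut-2-en-1-yl)phenyl]-2-(methoxymethoxy)ethanone | COCOCC(=O)c1cc(O[Si](C)(C)C(C)(C)C)c(O)cc1CC=C(C)C
F11 | step 8 | 1-[5-(tert-butyldimethylsilyloxy)-4-(2-methylbut-3-yn-2-yloxy)-2-(3-methylbut-2-en-1-yl)phenyl]-2-(methoxymethoxy)ethanone | COCOCC(=O)c1cc(O[Si](C)(C)C(C)(C)C)c(OC(C)(C)C#C)cc1CC=C(C)C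
F12 | step 15 | 2-fluoro-6-(methoxymethoxy)-4-[(3-methylbut-2-en-1-yl)oxy]benzoic acid | OC(=O)c1c(F)cc(OCC=C(C)C)cc1OCOC
F13 | step 15 | (1H-benzotriazol-1-yl){2-fluoro-6-(methoxymethoxy)-4-[(3-methylbut-2-en-1-yl)oxy]phenyl}methanone | O=C(c1c(F)cc(OCC=C(C)C)cc1OCOC)n1nnc2ccccc21
F14 | step 19 | 3,5-dihydroxy-2-[8-hydroxy-2,2-dimethyl-5-(3-methylbut-2-en-1-yl)-2H-chromen-6-yl]-7-[(3-methylbut-2-en-1-yl)oxy]-4H-chromen-4-one | Oc1c(-c2cc(O)c3OC(C)(C)C=Cc3c2CC=C(C)C)oc2cc(OCC=C(C)C)cc(O)c2c1=O
F15 | step 19 | 2-[8-(butanoyloxy)-2,2-dimethyl-5-(3-methylbut-2-en-1-yl)-2H-chromen-6-yl]-7-[(3-methylbut-2-en-1-yl)oxy]-4-oxo-4H-chromene-3,5-diyl dibutanoate | CCCC(=O)Oc1c(-c2cc(OC(=O)CCC)c3OC(C)(C)C=Cc3c2CC=C(C)C)oc2cc(OCC=C(C)C)cc(OC(=O)CCC)c2c1=O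
F16 | step 19 | 2-[8-(butanoyloxy)-2,2-dimethyl-5-(3-methylbut-2-en-1-yl)-2H-chromen-6-yl]-7-hydroxy-8-(2-methylbut-3-en-2-yl)-4-oxo-4H-chromene-3,5-diyl dibutanoate | CCCC(=O)Oc1c(-c2cc(OC(=O)CCC)c3OC(C)(C)C=Cc3c2CC=C(C)C)oc2c(C(C)(C)C=C)c(O)cc(OC(=O)CCC)c2c1=O
F17 | step 19 | 2-[8-(butanoyloxy)-2,2-dimethyl-5-(3-methylbut-2-en-1-yl)-2H-chromen-6-yl]-8-(2-methylbut-3-en-2-yl)-4-oxo-4H-chromene-3,5,7-triyl tributanoate | CCCC(=O)Oc1cc(OC(=O)CCC)c2c(=O)c(OC(=O)CCC)c(-c3cc(OC(=O)CCC)c4OC(C)(C)C=Cc4c3CC=C(C)C)oc2c1C(C)(C)C=C
A1 | alternative 1 | 4,6-dimethoxybenzofuran-2(3H)-one | O=C1Oc2cc(OC)cc(OC)c2C1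
A2 | alternative 1 | 4,6-dimethoxy-3,3-dimethylbenzofuran-2(3H)-one | O=C1Oc2cc(OC)cc(OC)c2C1(C)C
A3 | alternative 1 | 3,5-dimethoxy-2-(2-methylbut-3-en-2-yl)phenol | C=CC(C)(C)c1c(O)cc(OC)cc1OC
A4 | alternative 2 | 5,7-bis(methoxymethoxy)-8-(2-methylbut-3-en-2-yl)-4-oxo-4H-chromen-3-yl 6-bromo-8-(methoxymethoxy)-2,2-dimethyl-2H-chromene-5-carboxylate | C=CC(C)(C)c1c(OCOC)cc(OCOC)c2c(=O)c(OC(=O)c3c(Br)cc(OCOC)c4OC(C)(C)C=Cc34)coc12
A5 | alternative 2 | lactone-bridged flavonol with rings A to D complete and the C2' carbon as a lactone carbonyl bound to the 3-oxygen | C=CC(C)(C)c1c(OCOC)cc(OCOC)c2c(=O)c3OC(=O)c4c5C=CC(C)(C)Oc5c(OCOC)cc4-c3oc12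
A6 | alternative 3 | methyl 5-methyl-3-oxohex-4-enoate | COC(=O)CC(=O)C=C(C)C
A7 | alternative 3 | 3,4-dimethoxybenzyne | COC1=C(OC)C#CC=C1
A8 | alternative 3 | 2,3-dimethoxy-6-(trimethylsilyl)phenyl trifluoromethanesulfonate | COc1ccc([Si](C)(C)C)c(OS(=O)(=O)C(F)(F)F)c1OC
A9 | alternative 3 | methyl 2-[3,4-dimethoxy-2-(3-methylbut-2-enoyl)phenyl]acetate | COC(=O)Cc1ccc(OC)c(OC)c1C(=O)C=C(C)C
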